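**Assumption:** the target SMILES contains no stereocentre and no stereogenic double bond, so the compound is achiral and no asymmetric step is needed.

**Retrosynthetic overview**
- Target ⇐ its 7-O-MOM ether ⇐ deoxybenzoin (oxidation of the CH2) ⇐ β-keto ester (loss of the CO2Me carbon) ⇐ β-hydroxy ester.
- Key C–C bond: the bond between the two future carbonyl carbons, made by an intermolecular aldol addition of the lithium enolate of methyl (4-methoxyphenyl)acetate to 5-methoxy-7-(methoxymethoxy)-2,2-dimethyl-2H-chromene-6-carbaldehyde.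
- Chromene aldehyde ⇐ 2,4,6-trihydroxybenzaldehyde: para-O-(1,1-dimethylpropargyl) ether, mono-MOM ether, propargyl Claisen/oxa-6π closure next to the chelated OH, then methylation of that OH.
- Ring order: both benzene rings are bought; the pyran ring is the only ring formed (step 3), before the fragments are joined.

**Route**

Step 1
Reactants: 1 2,4,6-trihydroxybenzaldehyde; 2 3-chloro-3-methylbut-1-yne
Product: 3 2,6-dihydroxy-4-[(2-methylbut-3-yn-2-yl)oxy]benzaldehyde
Conditions: DBU (1.2 equiv), CuCl2·2H2O (1 mol %), MeCN, 0 °C → rt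
Reagents that add atoms: none
Why: The para OH is the only non-chelated and most acidic phenol, so one equivalent of base gives its phenoxide, which is O-alkylated by the copper-activated tertiary propargyl chloride (Cu-catalysed propargylic etherification).

Step 2
Reactants: 3 2,6-dihydroxy-4-[(2-methylbut-3-yn-2-yl)oxy]benzaldehyde
Product: 4 2-hydroxy-6-(methoxymethoxy)-4-[(2-methylbut-3-yn-2-yl)oxy]benzaldehyde
Conditions: MOMCl (1.1 equiv), iPr2NEt, CH2Cl2, 0 °C → rt
Reagents that add atoms: chloromethyl methyl ether (MOMCl), COCCl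
Why: The two ortho OH groups are equivalent, and after the first O-alkylation (Williamson-type acetal formation) the remaining OH is locked in a strong hydrogen bond to the aldehyde and does not react.

Step 3
Reactants: 4 2-hydroxy-6-(methoxymethoxy)-4-[(2-methylbut-3-yn-2-yl)oxy]benzaldehyde
Product: 7 5-hydroxy-7-(methoxymethoxy)-2,2-dimethyl-2H-chromene-6-carbaldehyde, via allenylphenol 5 (not isolated), via ortho-quinone methide 6 (not isolated)
Conditions: o-xylene, 140 °C, 12 h
Reagents that add atoms: none
Why: Aromatic propargyl Claisen rearrangement goes to the ortho carbon next to the chelated OH (bond fixation by the hydrogen-bonded chelate ring), then a 1,5-H shift and oxa-6π electrocyclisation close the pyran through the former ether oxygen; it is a pure isomerisation with no by-product and no stereocentre.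

Step 4
Reactants: 7 5-hydroxy-7-(methoxymethoxy)-2,2-dimethyl-2H-chromene-6-carbaldehyde
Product: 8 5-methoxy-7-(methoxymethoxy)-2,2-dimethyl-2H-chromene-6-carbaldehyde
Conditions: MeI, K2CO3, DMF, 40 °C
Reagents that add atoms: iodomethane (MeI), CI
Why: Williamson methylation of the only free phenol; a polar aprotic solvent and mild heat overcome the hydrogen bond to the aldehyde.

Step 5
Reactants: 9 methyl 2-(4-methoxyphenyl)acetate; 8 5-methoxy-7-(methoxymethoxy)-2,2-dimethyl-2H-chromene-6-carbaldehyde
Product: 11 methyl 3-hydroxy-3-[5-methoxy-7-(methoxymethoxy)-2,2-dimethyl-2H-chromen-6-yl]-2-(4-methoxyphenyl)propanoate (racemic diastereomer mixture), via lithium ester enolate 10 (not isolated)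
Conditions: LDA (commercial solution), THF, −78 °C; then 8, −78 °C; AcOH/THF quench at −78 °C
Reagents that add atoms: none
Why: Directed aldol addition of a preformed ester enolate to a non-enolisable aldehyde, quenched cold to prevent retro-aldol; the two new stereocentres form without control because both are erased in steps 6 to 8.

Step 6
Reactants: 11 methyl 3-hydroxy-3-[5-methoxy-7-(methoxymethoxy)-2,2-dimethyl-2H-chromen-6-yl]-2-(4-methoxyphenyl)propanoate
Product: 12 methyl 3-[5-methoxy-7-(methoxymethoxy)-2,2-dimethyl-2H-chromen-6-yl]-2-(4-methoxyphenyl)-3-oxopropanoate (racemic)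
Conditions: Dess–Martin periodinane, pyridine, CH2Cl2, 0 °C → rt
Reagents that add atoms: none
Why: Dess–Martin oxidation converts the hindered benzylic alcohol to the ketone under buffered, near-neutral conditions that spare the acid-sensitive electron-rich benzylic alcohol, the MOM ether and the chromene alkene.

Step 7
Reactants: 12 methyl 3-[5-methoxy-7-(methoxymethoxy)-2,2-dimethyl-2H-chromen-6-yl]-2-(4-methoxyphenyl)-3-oxopropanoate
Product: 13 1-[5-methoxy-7-(methoxymethoxy)-2,2-dimethyl-2H-chromen-6-yl]-2-(4-methoxyphenyl)ethan-1-one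
Conditions: LiCl, H2O, DMSO, 130 °C
Reagents that add atoms: none
Why: Krapcho dealkoxycarbonylation: chloride demethylates the ester by SN2, the β-keto carboxylate loses CO2 and water protonates the enolate; the hindered ketone resists retro-Claisen cleavage and the last stereocentre disappears.

Step 8
Reactants: 13 1-[5-methoxy-7-(methoxymethoxy)-2,2-dimethyl-2H-chromen-6-yl]-2-(4-methoxyphenyl)ethan-1-one
Product: 14 1-[5-methoxy-7-(methoxymethoxy)-2,2-dimethyl-2H-chromen-6-yl]-2-(4-methoxyphenyl)ethane-1,2-dione
Conditions: SeO2, 1,4-dioxane/H2O (20:1), 100 °C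
Reagents that add atoms: selenium dioxide, O=[Se]=O
Why: Riley oxidation of the doubly activated CH2 (α to the ketone and benzylic) gives the benzil; the chromene alkene has no allylic C–H (C2 is quaternary), so allylic oxidation cannot compete.

Step 9
Reactants: 14 1-[5-methoxy-7-(methoxymethoxy)-2,2-dimethyl-2H-chromen-6-yl]-2-(4-methoxyphenyl)ethane-1,2-dione
Product: 15 1-(7-hydroxy-5-methoxy-2,2-dimethyl-2H-chromen-6-yl)-2-(4-methoxyphenyl)ethane-1,2-dione
Conditions: 3 M aq. HCl, THF, 45 °C
Reagents that add atoms: none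
Why: Acid-catalysed acetal hydrolysis; a MOM ether ortho to a carbonyl is especially labile, aqueous THF rather than an alcohol avoids ketal formation at the diketone, and the mild temperature spares the 2,2-dimethylchromene.

**Compound list**
1 | 2,4,6-trihydroxybenzaldehyde | O=Cc1c(O)cc(O)cc1O | starting material
2 | 3-chloro-3-methylbut-1-yne | C#CC(C)(C)Cl | starting material
3 | 2,6-dihydroxy-4-[(2-methylbut-3-yn-2-yl)oxy]benzaldehyde | O=Cc1c(O)cc(OC(C)(C)C#C)cc1O | intermediate
4 | 2-hydroxy-6-(methoxymethoxy)-4-[(2-methylbut-3-yn-2-yl)oxy]benzaldehyde | O=Cc1c(O)cc(OC(C)(C)C#C)cc1OCOC | intermediate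
5 | 2,4-dihydroxy-6-(methoxymethoxy)-3-(3-methylbuta-1,2-dien-1-yl)benzaldehyde (allenylphenol) | O=Cc1c(O)c(C=C=C(C)C)c(O)cc1OCOC | intermediate (not isolated)
6 | (3Z)-2-hydroxy-6-(methoxymethoxy)-3-(3-methylbut-2-en-1-ylidene)-4-oxocyclohexa-1,5-diene-1-carbaldehyde (ortho-quinone methide) | O=CC1=C(O)/C(=C/C=C(C)C)C(=O)C=C1OCOC | intermediate (not isolated)
7 | 5-hydroxy-7-(methoxymethoxy)-2,2-dimethyl-2H-chromene-6-carbaldehyde | O=Cc1c(O)c2C=CC(C)(C)Oc2cc1OCOC | intermediate
8 | 5-methoxy-7-(methoxymethoxy)-2,2-dimethyl-2H-chromene-6-carbaldehyde | O=Cc1c(OC)c2C=CC(C)(C)Oc2cc1OCOC | intermediate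
9 | methyl 2-(4-methoxyphenyl)acetate | COC(=O)Cc1ccc(OC)cc1 | starting material
10 | lithium 1-methoxy-2-(4-methoxyphenyl)ethen-1-olate (lithium ester enolate) | COC(O[Li])=Cc1ccc(OC)cc1 | intermediate (not isolated)
11 | methyl 3-hydroxy-3-[5-methoxy-7-(methoxymethoxy)-2,2-dimethyl-2H-chromen-6-yl]-2-(4-methoxyphenyl)propanoate (racemic diastereomer mixture, no configuration assigned) | COC(=O)C(c1ccc(OC)cc1)C(O)c1c(OC)c2C=CC(C)(C)Oc2cc1OCOC | intermediate
12 | methyl 3-[5-methoxy-7-(methoxymethoxy)-2,2-dimethyl-2H-chromen-6-yl]-2-(4-methoxyphenyl)-3-oxopropanoate (racemic) | COC(=O)C(c1ccc(OC)cc1)C(=O)c1c(OC)c2C=CC(C)(C)Oc2cc1OCOC | intermediate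
13 | 1-[5-methoxy-7-(methoxymethoxy)-2,2-dimethyl-2H-chromen-6-yl]-2-(4-methoxyphenyl)ethan-1-one | COc1ccc(CC(=O)c2c(OC)c3C=CC(C)(C)Oc3cc2OCOC)cc1 | intermediate
14 | 1-[5-methoxy-7-(methoxymethoxy)-2,2-dimethyl-2H-chromen-6-yl]-2-(4-methoxyphenyl)ethane-1,2-dione | COc1ccc(C(=O)C(=O)c2c(OC)c3C=CC(C)(C)Oc3cc2OCOC)cc1 | intermediate
15 | 1-(7-hydroxy-5-methoxy-2,2-dimethyl-2H-chromen-6-yl)-2-(4-methoxyphenyl)ethane-1,2-dione (achiral) | COc1ccc(C(=O)C(=O)c2c(O)cc3c(c2OC)C=CC(C)(C)O3)cc1 | target

**Totals**
Total step count: 9. Longest linear sequence: 9 steps (1 → 15); compounds 2 and 9 are bought and used directly.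

**Three steps most likely to fail, each with a fallback**

Step 1 (mono-O-alkylation of a triphenol aldehyde; C-alkylation or over-alkylation may erode the yield). The fallback sets out from 1 and comes back at 7, replacing the propargyl ether chemistry by a phenol–enal condensation. Silylation of the para OH of 1 (TBSCl, imidazole, DMF, 0 °C) gives 4-[(tert-butyldimethylsilyl)oxy]-2,6-dihydroxybenzaldehyde F1. Mono-protection (MOMCl, iPr2NEt, CH2Cl2) gives 4-[(tert-butyldimethylsilyl)oxy]-2-hydroxy-6-(methoxymethoxy)benzaldehyde F2. Desilylation (TBAF, AcOH, THF, 0 °C) gives 2,4-dihydroxy-6-(methoxymethoxy)benzaldehyde F3. Heating F3 with 3-methylbut-2-enal and catalytic ethylenediammonium diacetate in toluene condenses the enal at the carbon between the two OH groups; the same ortho-quinone methide 6 forms and closes through the non-chelated OH to give 7.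

Step 3 (regiochemistry of the Claisen rearrangement: attack at the carbon next to the MOM ether would give the 7-hydroxy-5-MOM isomer). The fallback sets out from 3 and comes back at 7, setting the regiochemistry by symmetry and sterics instead of chelation. Heating the symmetric diol 3 (o-xylene, 140 °C) can place the allene at only one kind of ortho carbon and gives 5,7-dihydroxy-2,2-dimethyl-2H-chromene-6-carbaldehyde F4. One equivalent of MOMCl with iPr2NEt at −20 to 0 °C then protects the less hindered 7-OH, giving 7; the 5-OH lies in the peri pocket next to H-4. Either way the assignment is checked after step 4 by an NOE between the 5-OCH3 and H-4.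

Step 8 (SeO2 may react sluggishly, over-oxidise or touch the electron-rich chromene; partial MOM loss here is harmless because step 9 completes it). The fallback sets out from 13 and comes back at 14 by a two-stage enolate route. Deprotonation of 13 with KHMDS (THF, −78 °C) and hydroxylation with 2-(phenylsulfonyl)-3-phenyloxaziridine gives 2-hydroxy-1-[5-methoxy-7-(methoxymethoxy)-2,2-dimethyl-2H-chromen-6-yl]-2-(4-methoxyphenyl)ethan-1-one F5 (racemic). Dess–Martin oxidation with pyridine in CH2Cl2 then gives 14.

**Further compounds**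
F1 | step 1 | 4-[(tert-butyldimethylsilyl)oxy]-2,6-dihydroxybenzaldehyde | O=Cc1c(O)cc(O[Si](C)(C)C(C)(C)C)cc1O
F2 | step 1 | 4-[(tert-butyldimethylsilyl)oxy]-2-hydroxy-6-(methoxymethoxy)benzaldehyde | O=Cc1c(O)cc(O[Si](C)(C)C(C)(C)C)cc1OCOC
F3 | step 1 | 2,4-dihydroxy-6-(methoxymethoxy)benzaldehyde | O=Cc1c(O)cc(O)cc1OCOC
F4 | step 3 | 5,7-dihydroxy-2,2-dimethyl-2H-chromene-6-carbaldehyde | O=Cc1c(O)cc2OC(C)(C)C=Cc2c1O
F5 | step 8 | 2-hydroxy-1-[5-methoxy-7-(methoxymethoxy)-2,2-dimethyl-2H-chromen-6-yl]-2-(4-methoxyphenyl)ethan-1-one (racemic) | COc1ccc(C(O)C(=O)c2c(OC)c3C=CC(C)(C)Oc3cc2OCOC)cc1
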